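**Plan**

- Retrosynthetic cuts, in order: the ring A O–CH3 bond; the pyranone on ring B (aryl C–C(=O) bond and O–CMe2 bond); the aryl C–O bond of the lactone on ring B; the diaryl ether C–O bond on ring A; then the carboxyl, methoxy and formyl groups of ring A, back to 3,5-difluorotoluene.
- Enabling feature: on ring B the lactone oxygen is para to the pyranone oxygen and sits on the carbon between the methyl-bearing carbon and the carbon carrying the diaryl ether oxygen. Without that oxygen ring B is orcinol, and the ring A carboxyl, ortho to the ether bridge, can deliver it to the carbon para to the free phenol.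
- Forward order: ring A is dressed in four steps and joined to orcinol by SNAr; the acid is unmasked; the seven-membered lactone ring is closed oxidatively (first ring); the pyranone is annulated onto the regenerated phenol (second ring); the ring A methyl ether is cleaved last.
- The carboxyl group is carried as a 2-(trimethylsilyl)ethyl ester, because an ester flanked by methyl and aryloxy groups resists saponification; fluoride removes it without attack at the acyl carbon and without harm to the formyl group.
- Stereochemistry: the target has no stereocentre; the only sp3 ring carbon made on the way (in dienone 11) is transient and racemic.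

Key step: step 7

Remark: ring A is the formyl-bearing benzoyl ring, ring B the orcinol-derived ring; locants on the tricycle follow dibenzo[b,e][1,4]dioxepin-11-one numbering (ring A C1–C4, ether O5, ring B C6–C9, ester O10, carbonyl C11).

**Route**

Step 1
Reactants: 1 3,5-difluorotoluene
Product: 3 2,6-difluoro-4-methylbenzaldehyde, via aryllithium 2 (not isolated)
Conditions: n-BuLi, THF, −78 °C; DMF, −78 → 0 °C; aq. HCl
Reagents that add atoms: N,N-dimethylformamide, CN(C)C=O
Why: Directed ortho-lithiation removes the proton flanked by both fluorine atoms, the most acidic ring position, and aryllithium 2 is formylated by DMF (Bouveault-type formylation), the low temperature preventing loss of LiF to an aryne.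

Step 2
Reactants: 3 2,6-difluoro-4-methylbenzaldehyde
Product: 4 2-fluoro-6-methoxy-4-methylbenzaldehyde
Conditions: NaOMe (1.05 equiv), MeOH, 0 → 40 °C
Reagents that add atoms: sodium methoxide, C[O-].[Na+]
Why: Nucleophilic aromatic substitution of a fluoride ortho to the formyl group, in which the two fluorides are equivalent so only one mono-ether can form and the new methoxy donor slows a second displacement.

Step 3
Reactants: 4 2-fluoro-6-methoxy-4-methylbenzaldehyde
Product: 5 2-fluoro-3-iodo-6-methoxy-4-methylbenzaldehyde
Conditions: NIS, CF3CO2H, 0 °C → rt, dark
Reagents that add atoms: N-iodosuccinimide, O=C1CCC(=O)N1I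
Why: Electrophilic aromatic iodination is directed by the methoxy group to its para position, the carbon between fluorine and methyl, because the only other free carbon is ortho to methoxy and more crowded, while the formyl group is meta to both sites and does not discriminate.

Step 4
Reactants: 5 2-fluoro-3-iodo-6-methoxy-4-methylbenzaldehyde
Product: 6 2-(trimethylsilyl)ethyl 2-fluoro-3-formyl-4-methoxy-6-methylbenzoate
Conditions: Pd(OAc)2 (5 mol %), Xantphos, CO (1 atm), Me3SiCH2CH2OH, Et3N, toluene, 70 °C
Reagents that add atoms: carbon monoxide, [C-]#[O+]; 2-(trimethylsilyl)ethanol, C[Si](C)(C)CCO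
Why: Palladium-catalysed alkoxycarbonylation of an aryl iodide (oxidative addition to zerovalent palladium formed in the flask, CO insertion, alcoholysis of the acylpalladium) tolerates di-ortho-substituted iodides and aldehydes, and the non-nucleophilic base and solvent leave the activated fluoride alone.

Step 5
Reactants: 6 2-(trimethylsilyl)ethyl 2-fluoro-3-formyl-4-methoxy-6-methylbenzoate; 7 orcinol (5-methylbenzene-1,3-diol)
Product: 8 2-(trimethylsilyl)ethyl 3-formyl-2-(3-hydroxy-5-methylphenoxy)-4-methoxy-6-methylbenzoate
Conditions: 7 (3 equiv), K2CO3, DMF, 50 °C
Reagents that add atoms: none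
Why: Nucleophilic aromatic substitution in which the fluoride of 6, lying between a formyl and an ester group, is displaced by the mono-phenoxide of orcinol, the symmetry of orcinol allowing only one mono-aryl ether, its excess suppressing double arylation, and the sparingly soluble KF posing little threat to the silylethyl ester at this temperature.

Step 6
Reactants: 8 2-(trimethylsilyl)ethyl 3-formyl-2-(3-hydroxy-5-methylphenoxy)-4-methoxy-6-methylbenzoate
Product: 9 3-formyl-2-(3-hydroxy-5-methylphenoxy)-4-methoxy-6-methylbenzoic acid
Conditions: n-Bu4NF, THF, 0 °C → rt; 1 M HCl
Reagents that add atoms: none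
Why: Fluoride attacks silicon and the 2-(trimethylsilyl)ethyl ester fragments to carboxylate, ethylene and Me3SiF (β-elimination), so the ester flanked by methyl and aryloxy groups is unmasked without attack at its hindered carbonyl and without base strong enough to harm the formyl group.

Step 7
Reactants: 9 3-formyl-2-(3-hydroxy-5-methylphenoxy)-4-methoxy-6-methylbenzoic acid
Product: 12 7-hydroxy-3-methoxy-1,9-dimethyl-11-oxo-11H-dibenzo[b,e][1,4]dioxepine-4-carbaldehyde (depsidone phenol), via aryloxyiodane 10 (not isolated), via acyloxy dienone 11 (not isolated)
Conditions: PhI(OAc)2 (1.05 equiv, slow addition), (CF3)2CHOH, 0 °C, 0.01 M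
Reagents that add atoms: none
Why: Proposed new method: ligand exchange puts the ring B phenol oxygen of 9 on trivalent iodine (10), departure of iodobenzene leaves a phenoxenium-like ring whose para carbon (between the methyl-bearing and the aryloxy-bearing carbons) is attacked by the ring A carboxyl oxygen to give acyloxy dienone 11, and loss of the proton on that carbon re-aromatises ring B to the para-hydroxyaryl ester 12; the closest known reactions are PhI(OAc)2-mediated dearomatising spirolactonisation of phenols carrying a tethered acid and para-acyloxylation of phenols, neither of which has been used to close a fused seven-membered lactone. The one ring formed is the seven-membered dioxepinone, closed by C–O bond formation in a 7-exo-trig sense (the carboxyl oxygen adds to a trigonal ring B carbon whose π partner lies outside the new ring). No stereocentre remains, since the sp3 carbon of 11 is lost on tautomerisation. The step needs attack para and not ortho to the oxidised oxygen although both carbons next to the ether bridge are within reach: the para carbon carries the larger share of positive charge and is supported by the adjacent methyl group, while the ortho carbon sits between two oxygens and beside the bulky iodine ligand. It also needs oxidation to stop after one turnover, which one equivalent of oxidant added slowly at high dilution in the non-nucleophilic fluoroalcohol should secure, because no water or alcohol is present to take the ring on to a quinone or quinone ketal. The hindered ester is made with the carboxylate as nucleophile, so the di-ortho-substituted acyl carbon is never attacked.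

Step 8
Reactants: 12 depsidone phenol; 13 3-methylbut-2-enoic acid
Product: 15 mollicellin B methyl ether (12 with a 2,2-dimethyl-2,3-dihydropyran-4-one fused across C7–C8: ring oxygen on C7 and ketone carbon on C8), via hydroxyaryl enone 14 (not isolated)
Conditions: 13 (1.5 equiv), P2O5/MeSO3H (1:10 w/w), 50 °C
Reagents that add atoms: none
Why: Friedel–Crafts acylation by the mixed methanesulfonic anhydride formed in the flask occurs on ring B at C8, the carbon between the phenol and the methyl group and para to the bridging ether oxygen (the usual acylation site of orcinol derivatives, whereas C6 lies in the bay beside the ring A formyl group and ring A is deactivated), and enone 14 closes by 6-endo-trig oxa-Michael addition to the 2,2-dimethylchroman-4-one, as in the standard P2O5/MeSO3H chromanone annulation of phenols.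

Step 9
Reactants: 15 mollicellin B methyl ether
Product: 16 mollicellin B
Conditions: BCl3 (3 equiv), CH2Cl2, −78 → 0 °C; H2O
Reagents that add atoms: none
Why: BCl3 chelates the formyl oxygen and the neighbouring methoxy oxygen in a six-membered ring and chloride removes the methyl group (chelation-controlled ether cleavage ortho to a carbonyl group), which at low temperature leaves the aryl lactone, the diaryl ether and the pyranone alkyl aryl ether, none of which can form such a chelate, untouched.

**Compound list**

1 | 3,5-difluorotoluene | Cc1cc(F)cc(F)c1 | starting material
2 | (2,6-difluoro-4-methylphenyl)lithium (not isolated) | [Li]c1c(F)cc(C)cc1F | intermediate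
3 | 2,6-difluoro-4-methylbenzaldehyde | Cc1cc(F)c(C=O)c(F)c1 | intermediate
4 | 2-fluoro-6-methoxy-4-methylbenzaldehyde | Cc1cc(F)c(C=O)c(OC)c1 | intermediate
5 | 2-fluoro-3-iodo-6-methoxy-4-methylbenzaldehyde | Cc1cc(OC)c(C=O)c(F)c1I | intermediate
6 | 2-(trimethylsilyl)ethyl 2-fluoro-3-formyl-4-methoxy-6-methylbenzoate | Cc1cc(OC)c(C=O)c(F)c1C(=O)OCC[Si](C)(C)C | intermediate
7 | orcinol (5-methylbenzene-1,3-diol) | Cc1cc(O)cc(O)c1 | starting material
8 | 2-(trimethylsilyl)ethyl 3-formyl-2-(3-hydroxy-5-methylphenoxy)-4-methoxy-6-methylbenzoate | Cc1cc(OC)c(C=O)c(Oc2cc(C)cc(O)c2)c1C(=O)OCC[Si](C)(C)C | intermediate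
9 | 3-formyl-2-(3-hydroxy-5-methylphenoxy)-4-methoxy-6-methylbenzoic acid | Cc1cc(OC)c(C=O)c(Oc2cc(C)cc(O)c2)c1C(=O)O | intermediate
10 | acetoxy(phenyl)iodane bound through the ring B phenol oxygen of 9 (not isolated) | CC(=O)OI(Oc1cc(C)cc(Oc2c(C=O)c(OC)cc(C)c2C(=O)O)c1)c1ccccc1 | intermediate
11 | 4-acyloxycyclohexa-2,5-dienone tautomer of 12, racemic at the sp3 carbon C9a (not isolated) | Cc1cc(OC)c(C=O)c2c1C(=O)OC1C(C)=CC(=O)C=C1O2 | intermediate
12 | 7-hydroxy-3-methoxy-1,9-dimethyl-11-oxo-11H-dibenzo[b,e][1,4]dioxepine-4-carbaldehyde (depsidone phenol) | Cc1cc(OC)c(C=O)c2c1C(=O)Oc1c(C)cc(O)cc1O2 | intermediate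
13 | 3-methylbut-2-enoic acid | CC(C)=CC(=O)O | starting material
14 | 7-hydroxy-3-methoxy-1,9-dimethyl-8-(3-methylbut-2-enoyl)-11-oxo-11H-dibenzo[b,e][1,4]dioxepine-4-carbaldehyde (not isolated) | Cc1cc(OC)c(C=O)c2c1C(=O)Oc1c(C)c(C(=O)C=C(C)C)c(O)cc1O2 | intermediate
15 | mollicellin B methyl ether (ring A methoxy; pyranone fused on ring B) | Cc1cc(OC)c(C=O)c2c1C(=O)Oc1c(cc3c(c1C)C(=O)CC(C)(C)O3)O2 | intermediate
16 | mollicellin B | Cc1cc(O)c(C=O)c2c1C(=O)Oc1c(cc3c(c1C)C(=O)CC(C)(C)O3)O2 | target

**Count**

Total steps: 9. Longest linear sequence: 9 steps (1 → 16); orcinol 7 and acid 13 enter as purchased materials.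

**Steps most likely to fail**

1. Step 7 (proposed new method). The oxidised phenol may be captured at the ortho carbon between the two oxygens, ring B may be oxidised a second time, or the oxidised phenol may couple with a second molecule before the carboxyl group closes the ring.
Fallback with known chemistry, setting out from 9 and returning at 12: the oxygen is installed first and the lactone is then closed by classical acyl activation. Teuber oxidation of the phenol of 9 with potassium nitrosodisulfonate, (KSO3)2NO, in KH2PO4-buffered aqueous acetone should give the para-quinone acid F1, para-quinone formation being the normal course when the para carbon is free. Reduction with Na2S2O4 in a two-phase mixture should give the hydroquinone acid F2. Lactonisation with 2-chloro-1-methylpyridinium iodide and Et3N in CH2Cl2 at high dilution should then give 12, because only the hydroxyl ortho to the ether bridge can reach the activated acid through a seven-membered ring. This gives up the advantage of never attacking the hindered acyl carbon, but closure of 2-(2-hydroxyaryloxy)benzoic acids is the established entry to this lactone class.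

2. Step 8. In the strongly acidic medium the hindered aryl lactone may suffer acyl–oxygen cleavage and reclose onto a ring B carbon, the formyl group may condense with the electron-rich ring B of a second molecule, or acylation may occur at the other ortho carbon.
Fallback, setting out from 12 and returning at 15: the acyl group is introduced under neutral conditions. Iodination ortho to the phenol and para to the ether oxygen (NIS, MeCN, 0 °C) should give the ring B iodophenol F4, with any regioisomer removed at this stage. Carbonylative Stille coupling of F4 with tributyl(2-methylprop-1-enyl)stannane (CC(C)=C[Sn](CCCC)(CCCC)CCCC) under CO (1 atm) with Pd(PPh3)4 in dioxane at 80 °C should give hydroxyaryl enone 14. Brief treatment with Et3N closes 14 by oxa-Michael addition to 15.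

3. Step 3. Iodination may also take place ortho to the methoxy group, between methoxy and methyl, giving regioisomers that are hard to separate, or may be sluggish on the formyl-deactivated ring.
Fallback, setting out from 3 and returning at 5: the order of iodination and methoxide substitution is reversed. Iodination of the symmetrical aldehyde 3 (NIS, CF3SO3H, 0 °C → rt), whose two free ring carbons are equivalent, can only give 2,6-difluoro-3-iodo-4-methylbenzaldehyde F3. NaOMe in MeOH should then displace the fluoride remote from iodine (flanked by formyl and hydrogen) in preference to the one wedged between formyl and iodine, giving 5.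

**Further compounds**

F1 | step 7 | 3-formyl-4-methoxy-6-methyl-2-[(5-methyl-3,6-dioxocyclohexa-1,4-dien-1-yl)oxy]benzoic acid | Cc1cc(OC)c(C=O)c(OC2=CC(=O)C=C(C)C2=O)c1C(=O)O
F2 | step 7 | 2-(2,5-dihydroxy-3-methylphenoxy)-3-formyl-4-methoxy-6-methylbenzoic acid | Cc1cc(OC)c(C=O)c(Oc2cc(O)cc(C)c2O)c1C(=O)O
F3 | step 3 | 2,6-difluoro-3-iodo-4-methylbenzaldehyde | Cc1cc(F)c(C=O)c(F)c1I
F4 | step 8 | 7-hydroxy-8-iodo-3-methoxy-1,9-dimethyl-11-oxo-11H-dibenzo[b,e][1,4]dioxepine-4-carbaldehyde | Cc1cc(OC)c(C=O)c2c1C(=O)Oc1c(C)c(I)c(O)cc1O2
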